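**Retrosynthetic overview**
- The target comes from one BCl3 unmasking of a biflavone that carries three benzyl ethers (apigenin half) and a 5-OMe (C-methylated half).
- Key disconnection: the C3'–C8'' biaryl bond, cut between two finished flavones. Both carbons are natural donors, so ring B of the C-methylated flavone is inverted into an acceptor (an aryloxy-λ3-iodane, an aromatic enolonium equivalent). C8–H of tri-O-benzylapigenin is the donor.
- Apigenin half: bought with all three rings in place and only O-benzylated.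
- C-methylated half: ring C is closed last, by aldol, oxa-Michael and dehydrogenation of an ortho-hydroxyacetophenone with 4-hydroxybenzaldehyde (ring B is bought).
- Ring A of that half: 2,6-dimethoxytoluene → mirror-symmetric 3,5-dimethoxy-4-methylphenol (C–H borylation/oxidation) → Fries acylation, which makes the 6-methyl pattern unambiguous.

Assumption: the SMILES holds no stereocentre and no defined axis. The 3'–8'' axis has only OH, OH and ring O as ortho groups and is taken as freely rotating, so the target is made as the one achiral compound drawn.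

**Step 1**
Reactants: 1 2,6-dimethoxytoluene
Product: 3 3,5-dimethoxy-4-methylphenol, via aryl pinacol boronate 2 (not isolated)
Conditions: [Ir(OMe)(cod)]2 (1.5 mol %), 4,4'-di-tert-butyl-2,2'-bipyridine (3 mol %), B2pin2 (0.55 equiv), THF, 80 °C, 16 h; evaporate; then KHSO5 (as 2KHSO5·KHSO4·K2SO4, 1.05 equiv), acetone–H2O 1:1, rt, 10 min
Reagents that add atoms: bis(pinacolato)diboron CC1(C)OB(OC1(C)C)B1OC(C)(C)C(C)(C)O1; potassium peroxymonosulfate [K+].[O-]S(=O)(=O)OO
Why: Sterically governed iridium-catalysed C–H borylation (Hartwig–Miyaura type) reaches only C4–H, the one ring hydrogen with no ortho substituent, and one-pot peroxymonosulfate oxidation of the C–B bond (1,2-aryl shift from boron to oxygen) gives the mirror-symmetric phenol, with no stereocentre formed.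

**Step 2**
Reactants: 3 3,5-dimethoxy-4-methylphenol
Product: 5 1-(6-hydroxy-2,4-dimethoxy-3-methylphenyl)ethan-1-one, via aryl acetate 4 (not isolated)
Conditions: Ac2O (1.1 equiv), BF3·OEt2 (as medium), 70 °C, 2 h; aqueous NaOAc work-up
Reagents that add atoms: acetic anhydride CC(=O)OC(C)=O
Why: O-acetylation followed by BF3-promoted Fries rearrangement ends at the chelated ortho-hydroxy ketone, and since the para position is blocked by methyl and the two ortho positions of 3 are symmetry-equivalent, only one regioisomer can form, which fixes the later 6-methyl (not 8-methyl) pattern.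

**Step 3**
Reactants: 5 1-(6-hydroxy-2,4-dimethoxy-3-methylphenyl)ethan-1-one; 6 4-hydroxybenzaldehyde
Product: 9 2-(4-hydroxyphenyl)-5,7-dimethoxy-6-methyl-4H-chromen-4-one, via chalcone 7 (not isolated), via flavanone 8 (not isolated)
Conditions: pyrrolidine (0.5 equiv), I2 (10 mol %), DMSO, 140 °C, 12 h
Reagents that add atoms: none
Why: A domino Claisen–Schmidt condensation (pyrrolidine iminium/enamine catalysis), oxa-Michael closure through the only free ortho OH and I2/DMSO dehydrogenation builds ring C in one pot and tolerates the free para-phenol, and the C2 stereocentre of racemic 8 is transient and erased in 9.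

**Step 4**
Reactants: 10 apigenin
Product: 11 5,7-bis(benzyloxy)-2-[4-(benzyloxy)phenyl]-4H-chromen-4-one
Conditions: BnBr (4.5 equiv), K2CO3 (5 equiv), DMF, 90 °C, 24 h
Reagents that add atoms: benzyl bromide BrCc1ccccc1
Why: Exhaustive Williamson etherification (heat and excess reagent overcome the chelated 5-OH) removes every phenol that could bind the oxidant in step 5 and gives the 5,7-dialkoxy pattern whose electrophilic substitution goes to C8, with no stereocentre formed.

**Step 5** (key step)
Reactants: 9 2-(4-hydroxyphenyl)-5,7-dimethoxy-6-methyl-4H-chromen-4-one; 11 5,7-bis(benzyloxy)-2-[4-(benzyloxy)phenyl]-4H-chromen-4-one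
Product: 14 5,7-bis(benzyloxy)-2-[4-(benzyloxy)phenyl]-8-[5-(5,7-dimethoxy-6-methyl-4-oxo-4H-chromen-2-yl)-2-hydroxyphenyl]-4H-chromen-4-one, via aryloxy-λ3-iodane 12 (not isolated), via ortho-dienone 13 (not isolated)
Conditions: 9, PhI(OCOCF3)2 (1.0 equiv), CH2Cl2–MeCN, −40 °C, 10 min; this solution added over 1 h to 11 (3 equiv, excess recovered) in (CF3)2CHOH–CH2Cl2 3:1, 0 °C → rt
Reagents that add atoms: [bis(trifluoroacetoxy)iodo]benzene O=C(OI(OC(=O)C(F)(F)F)c1ccccc1)C(F)(F)F (its atoms stay only in 12)
Why: Proposed new method: ligand exchange of the only free phenol at trivalent iodine gives 12, whose O–I bond ionises in hexafluoroisopropanol (PhI as hypernucleofuge) to a phenoxenium-type species, so that C3', normally a donor carbon ortho to OH, becomes an acceptor (aromatic enolonium equivalent); the substituted C1' is closed to a bulky π-nucleophile, so C8–H of 11 (the established site of electrophilic substitution in 5,7-dialkoxyflavones, C6 being squeezed between two benzyloxy groups) attacks C3' in a Friedel–Crafts sense, and racemic dienone 13 tautomerises to the phenol so that no stereocentre remains; the closest known reaction types are the PhI(OCOCF3)2 dearomatisation of 4'-hydroxyflavones to protoflavone para-quinols (same activated ring B, oxygen nucleophile), Kita-type hypervalent-iodine phenol–arene oxidative cross-coupling in fluoroalcohols, and the acid-promoted quinone monoacetal–arene biaryl coupling.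

**Step 6**
Reactants: 14 5,7-bis(benzyloxy)-2-[4-(benzyloxy)phenyl]-8-[5-(5,7-dimethoxy-6-methyl-4-oxo-4H-chromen-2-yl)-2-hydroxyphenyl]-4H-chromen-4-one
Product: 15 8-[2-hydroxy-5-(5-hydroxy-7-methoxy-6-methyl-4-oxo-4H-chromen-2-yl)phenyl]-5,7-dihydroxy-2-(4-hydroxyphenyl)-4H-chromen-4-one (target)
Conditions: BCl3 (10 equiv), pentamethylbenzene (10 equiv), CH2Cl2, −78 °C, 1 h, then 0 °C, 2 h; MeOH then aqueous HCl work-up
Reagents that add atoms: none
Why: In this Lewis acid ether cleavage BCl3 removes the aryl benzyl ethers at low temperature while pentamethylbenzene traps the benzyl cation (Friedel–Crafts scavenging), and it cleaves only the methyl ether that can chelate boron to the C4 carbonyl (the crowded 5-OMe), so the non-chelating 7-OMe survives and no stereocentre is involved.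

**Compound list**
1 | 2,6-dimethoxytoluene | COc1cccc(OC)c1C | starting material
2 | 2-(3,5-dimethoxy-4-methylphenyl)-4,4,5,5-tetramethyl-1,3,2-dioxaborolane | COc1cc(cc(OC)c1C)B1OC(C)(C)C(C)(C)O1 | intermediate
3 | 3,5-dimethoxy-4-methylphenol | COc1cc(O)cc(OC)c1C | intermediate
4 | 3,5-dimethoxy-4-methylphenyl acetate | COc1cc(OC(C)=O)cc(OC)c1C | intermediate
5 | 1-(6-hydroxy-2,4-dimethoxy-3-methylphenyl)ethan-1-one | CC(=O)c1c(O)cc(OC)c(C)c1OC | intermediate
6 | 4-hydroxybenzaldehyde | O=Cc1ccc(O)cc1 | starting material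
7 | (E)-1-(6-hydroxy-2,4-dimethoxy-3-methylphenyl)-3-(4-hydroxyphenyl)prop-2-en-1-one | COc1cc(O)c(C(=O)/C=C/c2ccc(O)cc2)c(OC)c1C | intermediate
8 | racemic 2-(4-hydroxyphenyl)-5,7-dimethoxy-6-methylchroman-4-one | COc1cc2OC(c3ccc(O)cc3)CC(=O)c2c(OC)c1C | intermediate
9 | 2-(4-hydroxyphenyl)-5,7-dimethoxy-6-methyl-4H-chromen-4-one | COc1cc2oc(-c3ccc(O)cc3)cc(=O)c2c(OC)c1C | intermediate
10 | apigenin (5,7-dihydroxy-2-(4-hydroxyphenyl)-4H-chromen-4-one) | O=c1cc(-c2ccc(O)cc2)oc2cc(O)cc(O)c12 | starting material
11 | 5,7-bis(benzyloxy)-2-[4-(benzyloxy)phenyl]-4H-chromen-4-one | O=c1cc(-c2ccc(OCc3ccccc3)cc2)oc2cc(OCc3ccccc3)cc(OCc3ccccc3)c12 | intermediate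
12 | [4-(5,7-dimethoxy-6-methyl-4-oxo-4H-chromen-2-yl)phenoxy](phenyl)-λ3-iodanyl trifluoroacetate | COc1cc2oc(-c3ccc(OI(OC(=O)C(F)(F)F)c4ccccc4)cc3)cc(=O)c2c(OC)c1C | intermediate
13 | racemic 5,7-bis(benzyloxy)-2-[4-(benzyloxy)phenyl]-8-[3-(5,7-dimethoxy-6-methyl-4-oxo-4H-chromen-2-yl)-6-oxocyclohexa-2,4-dien-1-yl]-4H-chromen-4-one | O=C1C=CC(=CC1c1c(OCc2ccccc2)cc(OCc2ccccc2)c2c(=O)cc(-c3ccc(OCc4ccccc4)cc3)oc12)c1cc(=O)c2c(OC)c(C)c(OC)cc2o1 | intermediate
14 | 5,7-bis(benzyloxy)-2-[4-(benzyloxy)phenyl]-8-[5-(5,7-dimethoxy-6-methyl-4-oxo-4H-chromen-2-yl)-2-hydroxyphenyl]-4H-chromen-4-one | COc1cc2oc(-c3ccc(O)c(-c4c(OCc5ccccc5)cc(OCc5ccccc5)c5c(=O)cc(-c6ccc(OCc7ccccc7)cc6)oc45)c3)cc(=O)c2c(OC)c1C | intermediate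
15 | 8-[2-hydroxy-5-(5-hydroxy-7-methoxy-6-methyl-4-oxo-4H-chromen-2-yl)phenyl]-5,7-dihydroxy-2-(4-hydroxyphenyl)-4H-chromen-4-one (6-methyl-7-O-methylamentoflavone, CNP0113589.0) | COc1cc2oc(-c3ccc(O)c(-c4c(O)cc(O)c5c(=O)cc(-c6ccc(O)cc6)oc45)c3)cc(=O)c2c(O)c1C | target

**Total step count:** 6. **Longest linear sequence:** 5 (steps 1, 2, 3, 5, 6); step 4 is the one-step side branch.

**Three steps most likely to fail**

**Step 5** is the main risk, and I expect 25–35 %.
- The activated ring B could be captured at C1' by trifluoroacetate or the fluoroalcohol, giving protoflavone-type quinol derivatives.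
- C8–H of a second molecule of the C-methylated flavone could compete as the donor. I expect this to be slower than attack by 11, because the 5-OMe is twisted out of conjugation between the 6-methyl and the carbonyl, and the 7-OMe is pushed towards C8. In addition, 11 is present in threefold excess and 12 is added slowly.
- Product 14 could be oxidised further. This is why the oxidant is consumed by 9 before it meets 14.

The fallback sets out from 5, uses 11 unchanged and comes back at 14. It keeps C3' as the acceptor carbon but fixes it in a discrete, redox-neutral reagent.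
- The condensation of step 3 is run with commercial 4-hydroxy-3-nitrobenzaldehyde to give 2-(4-hydroxy-3-nitrophenyl)-5,7-dimethoxy-6-methyl-4H-chromen-4-one F1.
- Fe powder and NH4Cl in EtOH–H2O at 80 °C reduce it to 2-(3-amino-4-hydroxyphenyl)-5,7-dimethoxy-6-methyl-4H-chromen-4-one F2.
- Diazotisation (NaNO2, aqueous HCl, 0 °C, then NaHCO3) gives the ortho-quinone diazide 2-(3-diazo-4-oxocyclohexa-1,5-dien-1-yl)-5,7-dimethoxy-6-methyl-4H-chromen-4-one F3.
- Slow addition of this diazide to 11 and Rh2(OAc)4 (2 mol %) in 1,2-dichloroethane at 40 °C generates an electrophilic rhodium carbenoid exactly at C3'. C8–H of 11 attacks it, and a proton shift gives 14. Wolff ring contraction is the side path to watch.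

**Step 3** may be slow.
- The ketone is flanked by two ortho substituents and the phenolic aldehyde is a weak acceptor.
- Traces of HI at 140 °C can cleave the 5-OMe or iodinate ring A.

The fallback sets out from 5 and comes back at 9. It works at the carboxylic acid oxidation level, so no dehydrogenation is needed.
- 5 is treated with LiN(SiMe3)2 (3.2 equiv) in THF at −78 °C and then with 4-acetoxybenzoyl chloride. This is a direct C-acylation of the ketone enolate and gives the same 1,3-diketone a Baker–Venkataraman rearrangement would give, 4-[3-(6-hydroxy-2,4-dimethoxy-3-methylphenyl)-3-oxopropanoyl]phenyl acetate F4.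
- Heating in aqueous HCl–AcOH at 100 °C closes ring C by cyclodehydration and hydrolyses the acetate in the same pot, giving 9.

**Step 6** may give three problems.
- C-benzylation of the phloroglucinol-type ring.
- Poorly soluble boron chelates that stop the reaction short.
- Some loss of the 7-OMe if the mixture is warmed too far.

The fallback sets out from 14 and comes back at 15. It separates the two kinds of ether cleavage into orthogonal operations.
- Hydrogenolysis (H2, 1 atm, Pd/C, THF–MeOH, rt, stopped at uptake of three equivalents) gives 8-[5-(5,7-dimethoxy-6-methyl-4-oxo-4H-chromen-2-yl)-2-hydroxyphenyl]-5,7-dihydroxy-2-(4-hydroxyphenyl)-4H-chromen-4-one F5.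
- AlCl3 in MeCN at 60 °C then removes only the carbonyl-chelated 5-OMe, giving 15.

**Further compounds**
F1 | step 5 | 2-(4-hydroxy-3-nitrophenyl)-5,7-dimethoxy-6-methyl-4H-chromen-4-one | COc1cc2oc(-c3ccc(O)c([N+](=O)[O-])c3)cc(=O)c2c(OC)c1C
F2 | step 5 | 2-(3-amino-4-hydroxyphenyl)-5,7-dimethoxy-6-methyl-4H-chromen-4-one | COc1cc2oc(-c3ccc(O)c(N)c3)cc(=O)c2c(OC)c1C
F3 | step 5 | 2-(3-diazo-4-oxocyclohexa-1,5-dien-1-yl)-5,7-dimethoxy-6-methyl-4H-chromen-4-one | COc1cc2oc(C3=CC(=[N+]=[N-])C(=O)C=C3)cc(=O)c2c(OC)c1C
F4 | step 3 | 4-[3-(6-hydroxy-2,4-dimethoxy-3-methylphenyl)-3-oxopropanoyl]phenyl acetate | COc1cc(O)c(C(=O)CC(=O)c2ccc(OC(C)=O)cc2)c(OC)c1C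
F5 | step 6 | 8-[5-(5,7-dimethoxy-6-methyl-4-oxo-4H-chromen-2-yl)-2-hydroxyphenyl]-5,7-dihydroxy-2-(4-hydroxyphenyl)-4H-chromen-4-one | COc1cc2oc(-c3ccc(O)c(-c4c(O)cc(O)c5c(=O)cc(-c6ccc(O)cc6)oc45)c3)cc(=O)c2c(OC)c1C
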